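The earlier runs and the new flask come from a simulation on assumed constants.

The flask is read at 40 h. Saturday's run, with the same charges of starting complex and incoming ligand, shows 56.2 % of its starting complex at 12.0 h and 55.6 % at 30.0 h, with a scatter of 1 percentage point. Tuesday's run has twice Saturday's scavenger and reads 56.7 % at 30.0 h.

| flask | starting complex | incoming ligand | scavenger | remark | time |
|---|---|---|---|---|---|
| Saturday's | 0.69 M | 0.414 M | 0.14 M | run made earlier |  |
| Tuesday's | 0.69 M | 0.414 M | 0.31 M | run made earlier |  |
| Sunday's | 0.69 M | 0.62 M | 0.207 M | run made earlier |  |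
| flask | 0.69 M | 0.414 M | 0.207 M |  | 40 h |

| run | time / h | starting complex / % | complex with two exchanged / % |
|---|---|---|---|
| Saturday's | 6.00 | 59.8 | 8.8 |
| Saturday's | 12.0 | 56.2 | 10.8 |
| Saturday's | 20.0 | 56.4 | 9.5 |
| Saturday's | 25.0 | 56.1 | 11.8 |
| Saturday's | 30.0 | 55.6 | 11.6 |
| Tuesday's | 2.50 | 65.3 | 7.4 |
| Tuesday's | 5.00 | 59.0 | 10.7 |
| Tuesday's | 10.0 | 55.8 | 12.2 |
| Tuesday's | 15.0 | 56.9 | 11.5 |
| Tuesday's | 30.0 | 56.7 | 9.3 |
| Sunday's | 3.00 | 54.0 | 14.3 |
| Sunday's | 8.00 | 45.0 | 17.1 |
| Sunday's | 15.0 | 44.8 | 16.6 |
| Sunday's | 25.0 | 42.4 | 19.1 |
| Sunday's | 30.0 | 43.8 | 16.2 |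

(each reading ± 1 percentage point)

- complex with two exchanged is meant together with its crystals
- leaving ligand is meant together with its idle adduct
- solid, in amounts per volume of the solution: crystals
- reactions considered so far: starting complex + incoming ligand -> leaving ligand + complex with one exchanged; complex with one exchanged + incoming ligand -> leaving ligand + complex with two exchanged; complex with two exchanged + incoming ligand -> leaving ligand + complex with three exchanged; leaving ligand + incoming ligand <-> idle adduct; scavenger + leaving ligand -> scavenged by-product; crystals <-> complex with two exchanged; leaving ligand -> by-product carried off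
- the earlier runs do not show how much of incoming ligand is bound; that part of a forecast is a guess

* part of the starting complex that has reacted at 40 h
* share of the unused incoming ligand that is free and not bound as idle adduct, at 40 h

Let n be the incoming ligand charged per starting complex charged, the ligand equivalents: 0.600 in this flask. Let c be the part of the starting complex reacted.

Two chemists dispute c. The first says each ligand finds a fresh complex, so c equals n, or 60.0 %. To him, the gap to Saturday's 44.4 % is ligand parked as idle adduct. The second points to Saturday's 11.6 % of complex with two exchanged. Ligand also lands on complex already exchanged, so the reacted part must go back into the reckoning.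

I side with the second and reckon it myself. I assume roughly equal step rates, so starting complex takes ligand in proportion to what remains of it. Putting the first answer back gives 42.0 %. The next round gives 45.6 %. The rounds close on 1 − exp(−n), which is 45.1 %. For Sunday's run the same rule gives 59.3 %, and its last reading implies 56.2 %. The runs do not show binding, so I give no figure for the free share.

The forecast, a little below my figure, gives 43.8 % and 40 %, holding that “scavenger changes only the speed”.

The flask gives 43.2 % reacted and 89.5 % free.

    starting complex + incoming ligand → leaving ligand + complex with one exchanged (k = 2.20 × 10⁻⁴ M⁻¹ s⁻¹)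
    complex with one exchanged + incoming ligand → leaving ligand + complex with two exchanged (k = 2.93 × 10⁻⁴ M⁻¹ s⁻¹)
    complex with two exchanged + incoming ligand → leaving ligand + complex with three exchanged (k = 2.58 × 10⁻⁴ M⁻¹ s⁻¹)
    leaving ligand + incoming ligand ⇌ idle adduct, settled at all times (K = 4.70 M⁻¹)
    scavenger + leaving ligand → scavenged by-product (k = 0.0103 M⁻¹ s⁻¹)
    crystals ⇌ complex with two exchanged, rate k6*(cs6 - [complex with two exchanged]) while solid is left; crystals form when [complex with two exchanged] > cs6 (solubility = 0.530 M, k = 0.0104 s⁻¹)
    leaving ligand → by-product carried off (k = 1.65 × 10⁻⁵ s⁻¹)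

The first view keeps the opening of the flask: at 1.05 h, complex with one exchanged is made 3.21 times faster than it is used up, each step taken net. At 40.0 h the flask holds 8.43 × 10⁻¹⁰ M of idle adduct, and this parking leaves c unmoved. Incoming ligand is the limiting reagent, with 0 % left against 57 % of starting complex. A neighbouring flask is this flask with 0.17 M of starting complex, so n becomes 2.44 and the rule gives 91.2 %. That neighbour reacts 92.9 %, with 58.8 % as complex with three exchanged.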